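**Plan**

Atom names: chroman O1, C2–C4, C4a, C5–C8, C8a; side chain C1'–C8', with C9' as the CO2H carbon. Retrosynthetic cuts, in order: C2'–C3' (sp3–sp2), O1–C2 (pyran ring), C4–C4a (arm to arene). In the other half the cuts are C7'=C8' and C4'–CH3.
Enabling feature: C2' is a primary carbon separated from O1 by C1' and the fully substituted C2, so a radical or alkylnickel at C2' has no β-leaving group, no π bond within reach and no stereocentre to scramble. C3' is the hydrogen-bearing end of the C3'=C4' alkene, so its E geometry can be stored in an alkenyl iodide.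
Both carbons are therefore made as iodides (like polarity) and joined by a nickel-catalysed reductive cross-electrophile coupling. It tolerates the C9' ester and completes the whole carbon skeleton in one event, and the two iodine atoms are the activating groups and leave in that step.
Forward: methylhydroquinone → silyl ether at the later C6 oxygen → ortho iodide → C5 arm by B-alkyl Suzuki coupling → pyran ring (the only ring made) by asymmetric allylic etherification → vinyl to 2-iodoethyl. In parallel, pent-4-yn-1-ol → alkenyl iodide → aldehyde → dienoate. Then union, then one-pot removal of silyl ether and ethyl ester.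
Stereochemistry: C2 (R in the target) comes from the chiral ligand in the allylic etherification. C3'=C4' (E) comes from syn methylalumination, kept through iodinolysis and coupling. C7'=C8' (E) comes from a stabilised ylide.

Key step: step 12

Assumption: the ligand enantiomer used is the one that furnishes the (S)-vinylchroman 9 from the E carbonate 8; the two ligand enantiomers are equally available, and the cyclisation shows which is needed.

Step 1
Reactants: 1 2-methylhydroquinone
Product: 2 2-methyl-4-(triisopropylsilyloxy)phenol
Conditions: TIPSCl (1.0 equiv), imidazole (2.2 equiv), DMF, 0 °C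
Reagents that add atoms: chlorotriisopropylsilane, CC(C)[Si](Cl)(C(C)C)C(C)C
Why: Phenol silylation: the bulky chlorosilane should react first at the hydroxyl with two free ortho positions rather than at the one flanked by the methyl group, and the minor isomer and the bis-ether are removed by chromatography.

Step 2
Reactants: 2 2-methyl-4-(triisopropylsilyloxy)phenol
Product: 3 2-iodo-6-methyl-4-(triisopropylsilyloxy)phenol
Conditions: NIS (1.05 equiv), TsOH·H2O (10 mol %), MeCN, 0 °C to rt, dark
Reagents that add atoms: N-iodosuccinimide, O=C1CCC(=O)N1I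
Why: Electrophilic aromatic iodination: the free hydroxyl is the strongest donor, its para position and one ortho position are occupied, and the positions next to the silyl ether are shielded by the isopropyl groups, so iodine should enter at the one free ortho position.

Step 3
Reactants: 4 (E)-3-methylpent-2-en-4-yn-1-ol
Product: 5 (E)-3-methylpenta-2,4-dien-1-ol
Conditions: H2 (1 atm, 1 equiv uptake), Pd/CaCO3 poisoned with Pb(OAc)2, quinoline, EtOAc, 0 °C
Reagents that add atoms: none
Why: Lindlar semihydrogenation: the poisoned palladium surface should take the terminal alkyne to the alkene and release it, leaving the trisubstituted E double bond and its geometry untouched.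

Step 4
Reactants: 3 2-iodo-6-methyl-4-(triisopropylsilyloxy)phenol; 5 (E)-3-methylpenta-2,4-dien-1-ol
Product: 7 2-[(3E)-5-hydroxy-3-methylpent-3-en-1-yl]-6-methyl-4-(triisopropylsilyloxy)phenol, via bis(9-BBN) adduct 6 (not isolated)
Conditions: 5, 9-BBN (2.2 equiv), THF, 0 °C to rt; then 3, PdCl2(dppf) (5 mol %), aq. K3PO4 (4 equiv), DMF, 50 °C, degassed
Reagents that add atoms: none
Why: Hydroboration followed by B-alkyl Suzuki–Miyaura coupling: one equivalent of 9-BBN caps the hydroxyl as a borinate, the second adds to the monosubstituted end of the diene with boron on the terminal carbon because the trisubstituted double bond is too hindered for this borane, and the base-activated primary alkylborane then transfers its alkyl group to the arylpalladium iodide formed from 3.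

Step 5
Reactants: 7 2-[(3E)-5-hydroxy-3-methylpent-3-en-1-yl]-6-methyl-4-(triisopropylsilyloxy)phenol
Product: 8 (2E)-5-[2-hydroxy-3-methyl-5-(triisopropylsilyloxy)phenyl]-3-methylpent-2-en-1-yl methyl carbonate
Conditions: ClCO2Me (1.1 equiv), pyridine (3 equiv), CH2Cl2, −20 °C
Reagents that add atoms: methyl chloroformate, COC(=O)Cl
Why: Chemoselective O-acylation: at low temperature with pyridine the unhindered primary allylic alcohol should be acylated well before the phenol, which is flanked by two ortho alkyl groups.

Step 6
Reactants: 8 (2E)-5-[2-hydroxy-3-methyl-5-(triisopropylsilyloxy)phenyl]-3-methylpent-2-en-1-yl methyl carbonate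
Product: 9 (2S)-2-ethenyl-2,8-dimethyl-6-(triisopropylsilyloxy)chroman
Conditions: Pd2(dba)3·CHCl3 (2 mol %), DACH-phenyl Trost ligand (6 mol %) of the enantiomeric series that gives the (S)-chroman, AcOH (1 equiv), CH2Cl2 (0.05 M), rt
Reagents that add atoms: none
Why: Palladium-catalysed asymmetric allylic alkylation (Tsuji–Trost etherification): zerovalent palladium ionises the carbonate to a π-allyl complex, the phenol attacks the methyl-bearing allyl terminus because only that closes a six-membered ring (6-exo), and the chiral pocket of the diphosphine decides which face of the allyl unit is attacked and so sets C2, with acetic acid slowing ring closure so that the diastereomeric complexes can equilibrate first.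

Step 7
Reactants: 9 (2S)-2-ethenyl-2,8-dimethyl-6-(triisopropylsilyloxy)chroman
Product: 11 2-[(2S)-2,8-dimethyl-6-(triisopropylsilyloxy)chroman-2-yl]ethanol, via B-alkyl-9-BBN 10 (not isolated)
Conditions: 9-BBN (1.5 equiv), THF, 0 °C to rt; then 3 M NaOH, 30% H2O2, 0 °C
Reagents that add atoms: hydrogen peroxide, OO
Why: Brown hydroboration–oxidation: 9-BBN places boron on the terminal carbon, away from the fully substituted C2, and alkaline peroxide replaces boron by oxygen without touching the silyl ether or the stereocentre.

Step 8
Reactants: 11 2-[(2S)-2,8-dimethyl-6-(triisopropylsilyloxy)chroman-2-yl]ethanol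
Product: 12 (2S)-2-(2-iodoethyl)-2,8-dimethyl-6-(triisopropylsilyloxy)chroman
Conditions: I2 (1.2 equiv), PPh3 (1.2 equiv), imidazole (1.5 equiv), CH2Cl2, 0 °C to rt
Reagents that add atoms: iodine, II
Why: Appel-type iodination: the alkoxyphosphonium salt of the primary alcohol is displaced by iodide in an SN2 step, and neither the aryl silyl ether nor the tertiary aryl ether reacts.

Step 9
Reactants: 13 pent-4-yn-1-ol
Product: 15 (E)-5-iodo-4-methylpent-4-en-1-ol, via alkenylalane 14 (not isolated)
Conditions: Me3Al (3 equiv), Cp2ZrCl2 (25 mol %), CH2Cl2, 0 °C to rt; then I2, THF, −30 °C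
Reagents that add atoms: trimethylaluminium, C[Al](C)C; iodine, II
Why: Negishi zirconium-catalysed methylalumination: after the hydroxyl is capped as an aluminium alkoxide, methyl and aluminium add syn across the alkyne with methyl on the internal carbon, and iodinolysis of the C–Al bond with retention fixes the E geometry of what becomes C3'=C4'.

Step 10
Reactants: 15 (E)-5-iodo-4-methylpent-4-en-1-ol
Product: 16 (E)-5-iodo-4-methylpent-4-enal
Conditions: PhI(OAc)2 (1.1 equiv), TEMPO (10 mol %), CH2Cl2, rt
Reagents that add atoms: none
Why: TEMPO/PhI(OAc)2 oxidation: the oxoammonium salt takes the primary alcohol to the aldehyde without over-oxidation and leaves the alkenyl iodide alone.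

Step 11
Reactants: 16 (E)-5-iodo-4-methylpent-4-enal; 17 ethyl 2-(triphenylphosphoranylidene)propanoate
Product: 18 ethyl (2E,6E)-7-iodo-2,6-dimethylhepta-2,6-dienoate
Conditions: 17 (1.2 equiv), CH2Cl2, rt
Reagents that add atoms: none
Why: Wittig olefination with a stabilised α-methyl ylide, which with an unbranched aldehyde favours the E trisubstituted enoate and so sets C7'=C8'.

Step 12
Reactants: 12 (2S)-2-(2-iodoethyl)-2,8-dimethyl-6-(triisopropylsilyloxy)chroman; 18 ethyl (2E,6E)-7-iodo-2,6-dimethylhepta-2,6-dienoate
Product: 19 ethyl (2E,6E)-9-[(2R)-2,8-dimethyl-6-(triisopropylsilyloxy)chroman-2-yl]-2,6-dimethylnona-2,6-dienoate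
Conditions: 12 (1.0 equiv), 18 (1.5 equiv), NiI2 (10 mol %), 4,4'-di-tert-butyl-2,2'-bipyridine (10 mol %), pyridine (10 mol %), Mn powder (3 equiv), DMPU, 40 °C, argon
Reagents that add atoms: none
Why: Zerovalent nickel, made from NiI2 and Mn, inserts into the C(sp2)–I bond of 18 with retention to give an alkenylnickel iodide (divalent nickel), a monovalent nickel iodide abstracts iodine from 12 to release the primary C2' radical, the radical is captured by the alkenylnickel species, and the resulting trivalent nickel forms the C2'–C3' bond by reductive elimination before Mn returns the metal to the zerovalent state. The closest known reaction type is the nickel/bipyridine-catalysed reductive cross-electrophile coupling of primary alkyl halides with aryl and alkenyl halides. No ring is closed and no stereocentre is made: C2 is quaternary and two atoms from the radical centre, so it cannot be touched (its descriptor changes from S to R only because the priorities change), and the E geometry of C3'=C4' is carried over because oxidative addition and reductive elimination at sp2 carbon both go with retention. The step needs cross-coupling to win over homocoupling, which rests on the two iodides being activated by different mechanisms (two-electron insertion at sp2 carbon, halogen-atom abstraction at sp3 carbon) and is helped by an excess of the shorter-route partner 18. The substrate closes the side paths: O1 is γ to C2', so no β-elimination can open the pyran ring; nickel at C3' stands trans to the C5' chain, so insertion into C7'=C8' would need a trans-cyclopentene; the trisubstituted enoate is a poor radical acceptor; and the silyl ether removes the C6 O–H, a fast hydrogen-atom donor that would quench the C2' radical.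

Step 13
Reactants: 19 ethyl (2E,6E)-9-[(2R)-2,8-dimethyl-6-(triisopropylsilyloxy)chroman-2-yl]-2,6-dimethylnona-2,6-dienoate
Product: 21 (2E,6E)-9-[(2R)-6-hydroxy-2,8-dimethylchroman-2-yl]-2,6-dimethylnona-2,6-dienoic acid, via phenol ethyl ester 20 (not isolated)
Conditions: TBAF (1.2 equiv), THF, 0 °C; then LiOH (10 equiv), MeOH/H2O, 45 °C, argon; 1 M HCl to pH 3
Reagents that add atoms: lithium hydroxide, [Li+].[OH-]
Why: Fluoride desilylation followed by ester saponification in one flask: fluoride cleaves the aryl O–Si bond, hydroxide attacks the ester carbonyl, neither reagent can reach C2 or the two alkenes, and air is excluded because the chromanolate is easily oxidised.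

**Compound list**

1 | 2-methylhydroquinone | Cc1cc(O)ccc1O | starting material
2 | 2-methyl-4-(triisopropylsilyloxy)phenol | Cc1cc(O[Si](C(C)C)(C(C)C)C(C)C)ccc1O | intermediate
3 | 2-iodo-6-methyl-4-(triisopropylsilyloxy)phenol | Cc1cc(O[Si](C(C)C)(C(C)C)C(C)C)cc(I)c1O | intermediate
4 | (E)-3-methylpent-2-en-4-yn-1-ol | C#C/C(C)=C/CO | starting material
5 | (E)-3-methylpenta-2,4-dien-1-ol | C=C/C(C)=C/CO | intermediate
6 | 9-{(3E)-5-[(9-borabicyclo[3.3.1]nonan-9-yl)oxy]-3-methylpent-3-en-1-yl}-9-borabicyclo[3.3.1]nonane | C1CC2CCCC(C1)B2CC/C(C)=C/COB1C2CCCC1CCC2 | intermediate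
7 | 2-[(3E)-5-hydroxy-3-methylpent-3-en-1-yl]-6-methyl-4-(triisopropylsilyloxy)phenol | Cc1cc(O[Si](C(C)C)(C(C)C)C(C)C)cc(CC/C(C)=C/CO)c1O | intermediate
8 | (2E)-5-[2-hydroxy-3-methyl-5-(triisopropylsilyloxy)phenyl]-3-methylpent-2-en-1-yl methyl carbonate | Cc1cc(O[Si](C(C)C)(C(C)C)C(C)C)cc(CC/C(C)=C/COC(=O)OC)c1O | intermediate
9 | (2S)-2-ethenyl-2,8-dimethyl-6-(triisopropylsilyloxy)chroman | C=C[C@]1(C)CCc2cc(O[Si](C(C)C)(C(C)C)C(C)C)cc(C)c2O1 | intermediate
10 | 9-{2-[(2R)-2,8-dimethyl-6-(triisopropylsilyloxy)chroman-2-yl]ethyl}-9-borabicyclo[3.3.1]nonane | C1CC2CCCC(C1)B2CC[C@]1(C)CCc2cc(O[Si](C(C)C)(C(C)C)C(C)C)cc(C)c2O1 | intermediate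
11 | 2-[(2S)-2,8-dimethyl-6-(triisopropylsilyloxy)chroman-2-yl]ethanol | OCC[C@]1(C)CCc2cc(O[Si](C(C)C)(C(C)C)C(C)C)cc(C)c2O1 | intermediate
12 | (2S)-2-(2-iodoethyl)-2,8-dimethyl-6-(triisopropylsilyloxy)chroman | ICC[C@]1(C)CCc2cc(O[Si](C(C)C)(C(C)C)C(C)C)cc(C)c2O1 | intermediate
13 | pent-4-yn-1-ol | C#CCCCO | starting material
14 | {(1E)-5-[(dimethylalumanyl)oxy]-2-methylpent-1-en-1-yl}dimethylalumane | C/C(=C\[Al](C)C)CCCO[Al](C)C | intermediate
15 | (E)-5-iodo-4-methylpent-4-en-1-ol | C/C(=C\I)CCCO | intermediate
16 | (E)-5-iodo-4-methylpent-4-enal | C/C(=C\I)CCC=O | intermediate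
17 | ethyl 2-(triphenylphosphoranylidene)propanoate | CCOC(=O)C(C)=P(c1ccccc1)(c1ccccc1)c1ccccc1 | starting material
18 | ethyl (2E,6E)-7-iodo-2,6-dimethylhepta-2,6-dienoate | C/C(=C\I)CC/C=C(\C)C(=O)OCC | intermediate
19 | ethyl (2E,6E)-9-[(2R)-2,8-dimethyl-6-(triisopropylsilyloxy)chroman-2-yl]-2,6-dimethylnona-2,6-dienoate | C/C(=C\CC[C@]1(C)CCc2cc(O[Si](C(C)C)(C(C)C)C(C)C)cc(C)c2O1)CC/C=C(\C)C(=O)OCC | intermediate
20 | ethyl (2E,6E)-9-[(2R)-6-hydroxy-2,8-dimethylchroman-2-yl]-2,6-dimethylnona-2,6-dienoate | C/C(=C\CC[C@]1(C)CCc2cc(O)cc(C)c2O1)CC/C=C(\C)C(=O)OCC | intermediate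
21 | (2E,6E)-9-[(2R)-6-hydroxy-2,8-dimethylchroman-2-yl]-2,6-dimethylnona-2,6-dienoic acid | C/C(=C\CC[C@]1(C)CCc2cc(O)cc(C)c2O1)CC/C=C(\C)C(=O)O | target

**Step count**

Total step count: 13. Longest linear sequence: 9 steps (1, 2, 4, 5, 6, 7, 8, 12, 13).

**Steps most likely to fail**

**Step 12.** Homocoupling of either iodide and reductive loss of iodine may outrun the cross-coupling. The fallback sets out from 9 and comes back at 19.
- 9 is hydroborated with 9-BBN as in step 7 to the borane 10.
- 10 is not oxidised but treated in the same flask with 18, PdCl2(dppf), AsPh3 and aqueous Cs2CO3 in DMF at rt (B-alkyl Suzuki–Miyaura coupling).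
- This is a two-electron transmetalation from boron, not a radical union of two halides, and it makes the oxidation of step 7 and step 8 unnecessary.
- It makes no compound outside the list (F0).

**Step 6.** Facial selectivity in the attack on the π-allyl complex may be poor. The fallback sets out from 7 and comes back at 9.
- Sharpless asymmetric epoxidation (Ti(OiPr)4, D-(−)-diisopropyl tartrate, t-BuOOH, 4 Å sieves, CH2Cl2, −20 °C) should give 2-{2-[(2R,3R)-3-(hydroxymethyl)-2-methyloxiran-2-yl]ethyl}-6-methyl-4-(triisopropylsilyloxy)phenol F1. Its configuration follows from the tartrate rule.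
- Catalytic camphorsulfonic acid in CH2Cl2 lets the phenol open the epoxide at its tertiary carbon (6-exo-tet, inversion) to (1R)-1-[(2S)-2,8-dimethyl-6-(triisopropylsilyloxy)chroman-2-yl]ethane-1,2-diol F2.
- PPh3, I2 and imidazole in hot toluene (Garegg–Samuelsson deoxygenation) turn the diol into the vinyl group of 9.

**Step 4.** Hydroboration may spread beyond the terminal double bond of the diene, and oxidative addition to the electron-rich iodophenolate may be sluggish. The fallback sets out from 3 and 4 and comes back at 7.
- Ac2O/pyridine gives 2-iodo-6-methyl-4-(triisopropylsilyloxy)phenyl acetate F3; the acetate blocks benzofuran formation.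
- Sonogashira coupling with 4 (PdCl2(PPh3)2, CuI, Et3N, rt) gives 2-[(3E)-5-hydroxy-3-methylpent-3-en-1-yn-1-yl]-6-methyl-4-(triisopropylsilyloxy)phenyl acetate F4.
- Diimide (2-nitrobenzenesulfonohydrazide, Et3N) saturates the alkyne and spares the trisubstituted alkene, giving 2-[(3E)-5-hydroxy-3-methylpent-3-en-1-yl]-6-methyl-4-(triisopropylsilyloxy)phenyl acetate F5.
- K2CO3/MeOH removes the acetate to give 7.

**Further compounds**

F0 | step 12 | none | none
F1 | step 6 | 2-{2-[(2R,3R)-3-(hydroxymethyl)-2-methyloxiran-2-yl]ethyl}-6-methyl-4-(triisopropylsilyloxy)phenol | OC[C@H]1O[C@]1(C)CCc2cc(O[Si](C(C)C)(C(C)C)C(C)C)cc(C)c2O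
F2 | step 6 | (1R)-1-[(2S)-2,8-dimethyl-6-(triisopropylsilyloxy)chroman-2-yl]ethane-1,2-diol | OC[C@@H](O)[C@]1(C)CCc2cc(O[Si](C(C)C)(C(C)C)C(C)C)cc(C)c2O1
F3 | step 4 | 2-iodo-6-methyl-4-(triisopropylsilyloxy)phenyl acetate | CC(=O)Oc1c(C)cc(O[Si](C(C)C)(C(C)C)C(C)C)cc1I
F4 | step 4 | 2-[(3E)-5-hydroxy-3-methylpent-3-en-1-yn-1-yl]-6-methyl-4-(triisopropylsilyloxy)phenyl acetate | CC(=O)Oc1c(C)cc(O[Si](C(C)C)(C(C)C)C(C)C)cc1C#C/C(C)=C/CO
F5 | step 4 | 2-[(3E)-5-hydroxy-3-methylpent-3-en-1-yl]-6-methyl-4-(triisopropylsilyloxy)phenyl acetate | CC(=O)Oc1c(C)cc(O[Si](C(C)C)(C(C)C)C(C)C)cc1CC/C(C)=C/CO
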